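The leftover of partner at the end is the number I look for first in oak and larch.

| setting | Monday's | Sunday's | oak | larch |
|---|---|---|---|---|
| starting material | 0.17 M | 0.17 M | 0.12 M | 0.17 M |
| partner | 0.25 M | 0.39 M | 0.250 M | 0.179 M |
| remark | run made earlier | run made earlier |  |  |
| time |  |  | 6.0 min | 6.0 min |

| run | time / min | target / % | side product / % |
|---|---|---|---|
| Monday's | 0.417 | 27 | 40 |
| Monday's | 0.833 | 33 | 51 |
| Monday's | 1.33 | 37 | 58 |
| Monday's | 1.50 | 39 | 61 |
| Monday's | 2.00 | 37 | 60 |
| Monday's | 2.50 | 37 | 64 |
| Monday's | 3.00 | 38 | 61 |
| Sunday's | 0.250 | 15 | 24 |
| Sunday's | 0.333 | 24 | 30 |
| Sunday's | 0.500 | 26 | 43 |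
| Sunday's | 0.833 | 32 | 54 |
| Sunday's | 1.33 | 38 | 60 |
| Sunday's | 2.00 | 40 | 63 |
| Sunday's | 3.00 | 39 | 60 |

(scatter of a reading: 1.5 percentage points)

- the analysis behind the earlier runs scatters by 1.5 percentage points, standard deviation

* the flask that ends with the higher share of target in all that became target or side product, or "neither" when 2 percentage points or less lies between them (oak / larch / neither)
* share of target in all that became target or side product, oak
* share of target in all that became target or side product, larch

Which of these numbers must I know well? Not the time: Monday's readings stand still within the scatter from 1.50 min on, and 6.0 min lies beyond that. Not the exact charge of starting material: in Sunday's run the target share is 38.5% at 0.250 min and 39.4% at 3.00 min, though the starting material falls between them. Nor the partner, between 0.25 M and 0.39 M: the last readings give shares of 38.4% and 39.4%. But larch holds 0.179 M of partner, below both runs, so its margin has to be known.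

The last readings put the side-product share z at 61.1%. Starting material is the limiting reagent in larch, at 0.17 M against 0.179 M of partner, and I assume one partner per side product. With charges a and b of starting material and partner, the spare partner is L = b − z·a, where 0.0751 M is its value for larch. That is 42.0% of larch's charge; oak has 0.177 M, or 70.7%. Both are positive, so I expect a target share of 38.9% in each flask.

The forecast gives 39% for oak, 39% for larch and neither, and says larch “nears partner exhaustion”, where my L stays positive.

The flasks give 38.1% for oak and 38.1% for larch: neither.

    starting material → target (k = 0.0160 s⁻¹)
    starting material → intermediate (k = 0.0260 s⁻¹)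
    partner + intermediate → side product (k = 1.50 M⁻¹ s⁻¹)

Partner ends at 70.3% of its charge in oak and 41.2% in larch, close to what L gave. In oak at 0.275 min, intermediate has a half-life of 2.1 s against partner, shorter than the 26.7 s of starting material's loss to intermediate. Oak holds intermediate at 0.00611% of the starting material charged at 3.00 min. A flask like oak with 0.062 M of partner has a negative L: it falls short by 0.0113 M, which is 9.44% of its starting material, and it ends with partner at 0.045% of its charge, intermediate at 10.3% of the starting material charged and a target share of 42.5%.

Readings and results were computed with made-up constants, and the scatter is random.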